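The ratio of starting material to free catalyst charged counts the turnovers a full conversion asks of each catalyst: 65.0 in the dusk run, 150 in the autumn run.

the same everywhere: free catalyst 0.20 mM
- dusk: starting material 13 mM; second substrate 40 mM; run made earlier
- autumn: starting material 30 mM; second substrate 40 mM; run made earlier
- flask: starting material 20 mM; second substrate 40.0 mM

- dusk (time / min: target / %): 0.667: 2; 1.33: 7; 2.00: 12; 2.50: 14; 3.00: 18; 4.00: 23
- autumn (time / min: target / %): 0.667: 3; 1.33: 5; 2.00: 10; 2.50: 9; 3.00: 15; 4.00: 23

(readings scatter by 1.5 percentage points)

1. factor on the rate of making target when 30% of the starting material are converted if second substrate is charged twice over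
2. factor on the rate when 30% of the starting material are converted if free catalyst is charged at 1.0 mM instead

- no earlier run changes the charge of free catalyst; that part of a forecast is a guess
- no earlier run changes the charge of second substrate; that part of a forecast is a guess

At 4.00 min both runs read 23%, which is 15.0 turnovers in the dusk run and 34.5 in the autumn run. The turnover counts thus stand in the ratio of the charges, 2.31, and I read the runs as pseudo-first-order in starting material, with a constant of 0.0653 min⁻¹.

For the flask I carry the turnover demand, the turnovers each catalyst charged must make to reach the conversion looked at: 30.0. Demand and constant together give a first turnover rate at that conversion of 4.57 min⁻¹.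

The weak link is the constant, taken from time zero. The first readings, 2% and 3%, lie below the 4.26% it predicts, so I reforge it from the stretch between 2.00 min and 4.00 min, averaged over both runs: 0.0724 min⁻¹. That reading gives a turnover rate of 5.07 min⁻¹ for each catalyst charged.

If each catalyst keeps that pace at 1.0 mM, the demand falls to 6.00 and I commit to a factor of 5.00. Neither run varies second substrate, so I guess 1 there.

The forecast commits to 1.5 (range 1 to 2.3) for second substrate and 4.5 (2.3 to 5.5) for the catalyst, the catalyst factor being shaded from its view that “Catalyst is most likely first order”. It differs from my numbers on both questions.

The simulation gives 0.975 for doubled second substrate and 3.72 for the catalyst, both below the forecast.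

    starting material + free catalyst ⇌ catalyst intermediate A (K = 14000 L mol⁻¹, k = 16.0 L mol⁻¹ s⁻¹)
    catalyst intermediate A → free catalyst + target (k = 0.660 s⁻¹)
    second substrate + free catalyst ⇌ catalyst intermediate B (K = 120 L mol⁻¹, k = 34.0 L mol⁻¹ s⁻¹)
    catalyst intermediate B → free catalyst + second product (k = 0.100 s⁻¹)
    2 second substrate → self-condensation product (k = 0.200 L mol⁻¹ s⁻¹)
    second substrate + free catalyst → spent catalyst (k = 0.0730 L mol⁻¹ s⁻¹)

At 0.600 min the flask has 62.6% of its second substrate left, and catalyst intermediate B, the resting state then, holds 59.3% of the catalyst, more than any other form. By 6.00 min self-condensation product stands at 16.1 mM, second substrate at 12.6%, and catalyst intermediate B at 22.7%. The flask meets its demand of 30.0 turnovers at 4.98 min, turning over 6.40 min⁻¹ per catalyst charged. At 1.0 mM of free catalyst the demand is 6.00 turnovers, and at that conversion each catalyst charged turns over 4.76 min⁻¹, slower than in the flask.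

The earlier runs and the new flask are simulated for an exercise.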